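Late in the winter run, a closed stirred flask in which free catalyst turns starting material into target beside a protic impurity, 55.7% of the charge is target at 2.50 h. The last interval still added 19 percentage points, so the readings show no ceiling, and what you need is how fast the fraction not yet target shrinks.

| flask | starting material | protic impurity | free catalyst | remark | time |
|---|---|---|---|---|---|
| midnight | 2.2 M | 0.22 M | 22 mM | run made earlier |  |
| winter | 1.1 M | 0.22 M | 22 mM | run made earlier |  |
| dusk | 2.2 M | 0.22 M | 11 mM | run made earlier |  |
| north | 2.2 M | 0.220 M | 22 mM | one stirred flow tank at steady state, fed with the mixture as stated, mean residence time 2.0 h |  |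
| south | 2.2 M | 0.220 M | 22 mM | a tube with plug flow, the mixed feed as stated, residence time 2.0 h | 2.0 h |
| east | 2.2 M | 0.220 M | 22 mM | a single well-mixed tank run continuously and read at steady state, 20.0 h in it on average |  |
| north-west | 2.2 M | 0.220 M | 22 mM | everything together in a closed stirred flask, run for 2.0 h | 2.0 h |

midnight run (percent of the starting material charged)

| time / min | target / % |
|---|---|
| 8.00 | 3.1 |
| 25.0 | 7.4 |
| 40.0 | 12.5 |
| 60.0 | 18.2 |
| 90.0 | 26.9 |
| 120 | 34.3 |

winter run (percent of the starting material charged)

| time / h | target / % |
|---|---|
| 0.200 | 5.8 |
| 0.333 | 10.4 |
| 0.500 | 15.4 |
| 0.833 | 24.4 |
| 1.33 | 36.6 |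
| 2.50 | 55.7 |

dusk run (percent of the starting material charged)

| time / h | target / % |
|---|---|
| 0.500 | 5.9 |
| 1.00 | 8.9 |
| 1.33 | 12.0 |
| 2.00 | 18.6 |
| 2.50 | 21.7 |

(each reading ± 0.5 percentage points)

- the stated concentrations are those of everything mixed, before any reaction; amounts are the same in each set-up
- the earlier runs were made in a closed, stirred flask

- the set-up with the highest amount of target at the outlet or at the end, in percent of the starting material put in ("none" if the first two lie within 2 percentage points) (north / south / east / north-west / none)
- amount of target at the outlet or at the end, in percent of the starting material put in, north
- amount of target at the outlet or at the end, in percent of the starting material put in, south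
- amount of target at the outlet or at the end, in percent of the starting material put in, east
- amount of target at the outlet or at the end, in percent of the starting material put in, north-west

Now go through the midnight run in slow motion, taking at each stage the log of the inverse of the fraction not yet target, divided by the time. In the first instants, at 8.00 min, this reads 0.236 h⁻¹, with the scatter weighing heavily on so small a reading. In the middle, at 60.0 min, it reads 0.201 h⁻¹, and at the end, at 120 min, 0.210 h⁻¹. So the readings of this run look like a pseudo-first-order decay, with a constant level within their scatter.

The constant does move between runs. Winter, with the smaller charge, reads 0.326 h⁻¹, more than midnight, and dusk, with half the catalyst, reads 0.103 h⁻¹, about half of midnight's. It follows the charge and the catalyst rather than the conversion, so I carry it unchanged into tanks fed this midnight charge.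

Then one number serves for each vessel: the stay number D (the Damköhler number), the constant times the time in the vessel, 0.420 for a stay of 2.0 h. A closed flask or tube leaves exp(−D) not yet target, while a tank, working throughout at its outlet composition, gives D over one plus D. My reckoning:

north, D = 0.420: target 29.6%

east, D = 4.20: target 80.8%

The closed flask and tube at 2.0 h simply repeat the midnight reading, 34.3%, which stands above my north figure.

The forecast, from its own fitted constant, gives 29.1% for north, 33.8% for south, 80.4% for east and 33.8% for north-west, naming east as best. Its ground for the carry-over is: “This sum is the same in a tank at steady state, so the constant k should carry over.”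

The flask gives 30.8% for north, 33.9% for south, 79.9% for east and 33.9% for north-west, with east best.

    starting material + free catalyst ⇌ catalyst intermediate A (K = 2.70 M⁻¹, k = 59.0 M⁻¹ h⁻¹)
    starting material + protic impurity → quenched substrate (k = 3.50 M⁻¹ h⁻¹)
    2 starting material → self-condensation product (k = 0.0420 M⁻¹ h⁻¹)
    catalyst intermediate B ⇌ free catalyst + target (K = 1.60 M, k = 24.0 h⁻¹)
    catalyst intermediate A → catalyst intermediate B (k = 1500 h⁻¹)

Read the stay number back from the tanks as target over what is not target. North gives 0.445 against the carried 0.420, and east, whose stay is ten times north's, gives 3.98 against 4.20. East stands highest through its back-mixing and longer stay taken together: with these two taken away, east's 79.9% falls to 33.9%.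

All runs were computed on assumed constants; scatter was added.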